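The readings are calculated for substances that don't exist.

Amounts were my starting point: at the last reading of each earlier run I added starting material, target and isomer of the product, and called the sum the kept share of the charge.

| flask | starting material | protic impurity | remark | time |
|---|---|---|---|---|
| north-west | 0.10 M | 0.045 M | run made earlier |  |
| south-west | 0.22 M | 0.045 M | run made earlier |  |
| north | 0.15 M | 0.022 M | run made earlier |  |
| flask | 0.15 M | 0.0450 M |  | 5.0 min |

| run | time / min | target / % | starting material / % | isomer of the product / % |
|---|---|---|---|---|
| north-west | 0.667 | 19 | 23 | 21 |
| north-west | 1.33 | 18 | 13 | 28 |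
| north-west | 2.00 | 9 | 8 | 36 |
| north-west | 3.00 | 8 | 5 | 41 |
| north-west | 4.00 | 0 | 4 | 47 |
| north-west | 5.00 | 1 | 3 | 44 |
| south-west | 0.250 | 13 | 43 | 9 |
| south-west | 0.833 | 18 | 16 | 18 |
| south-west | 1.33 | 12 | 10 | 25 |
| south-west | 2.00 | 10 | 8 | 33 |
| south-west | 3.00 | 6 | 5 | 37 |
| south-west | 4.00 | 3 | 0 | 40 |
| south-west | 5.00 | 2 | 3 | 46 |
| north | 1.00 | 16 | 23 | 24 |
| north | 2.00 | 15 | 4 | 41 |
| north | 3.00 | 5 | 4 | 45 |
| north | 4.00 | 5 | 4 | 50 |
| north | 5.00 | 2 | 3 | 54 |

(scatter of a reading: 2 percentage points)

1. the species that holds most of what was charged as starting material, at 5.0 min (isomer of the product / starting material / target)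
2. the largest share itself, whichever of these holds it, in percent of the starting material charged



I followed one molecule of starting material to a fork: it stays among those three species, or it goes missing. The north-west and south-west runs hold the flask's protic impurity and bracket its starting material. They kept 48.0% and 51.0%, on average 49.5%, so they stood at 1.02 molecules missing for each one kept, the loss odds, a branching ratio.

My first way was the cheap one: those two runs read 44% and 46% of isomer of the product, on average 45.0%. My second way started from the north run, which has the flask's starting material but half its impurity. It kept 59.0%, so its odds were 0.695. Assuming odds proportional to impurity gave the flask 1.42, a kept share of 41.3%. Taking off the 4.5 percentage points still unfinished left 36.8% of isomer.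

The ways parted by 8.2 points, and the second one cheated. Its proportion was my assumption, and the factor between the measured odds, 1.47, was smaller than the factor between the impurity charges, 2.05. I committed to 45.0%.

The forecast said isomer of the product at 45%, holding that “concentration of starting material has little effect on the isomer share”.

The flask gave isomer of the product at 46.3%, with 2.06% target and 1.70% starting material.

    starting material ⇌ target (K = 1.10, k = 0.0200 s⁻¹)
    starting material ⇌ isomer of the product (K = 250, k = 0.00790 s⁻¹)
    target ⇌ isomer of the product (k = 0.00700 s⁻¹)
    2 starting material → homo dimer (k = 0.0710 M⁻¹ s⁻¹)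
    starting material + protic impurity → quenched substrate (k = 0.350 M⁻¹ s⁻¹)

So this flask kept 50.1%, and its loss odds were 0.996 against my 1.02. A neighbouring flask, otherwise like it, had 4.00 times the protic impurity. A straight line through my two odds gave that neighbour 2.93, a kept share of 25.4%. The neighbour flask gave 20.6% isomer of the product, 0.233% target and 0.112% starting material, with 12.1% of the charge in homo dimer and 67.0% in quenched substrate.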